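The C5–C10 bond, shared by the two stereocentres of ring A (C1–C5, C10), is the one disconnection on which the route rests. A temporary ketone at C1 and a tert-butyl ester standing in for the C9 ketone make C10 a stabilised nucleophile six atoms from an allylic carbonate at C5. The C4 gem-dimethyl group folds the chain and denies the allyl unit any β-hydrogen. One palladium-catalysed asymmetric allylic alkylation then forms the ring, the quaternary C10 and the neighbouring C5–H centre bearing vinyl (C6–C7). Its precursor is an acyclic α-methyl β-keto ester ending in an (E)-allylic methyl carbonate. Later steps remove the C1 oxygen, extend vinyl, build the C9–C15 chain and attach the glyceride.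

Key step: step 8

Atom numbering: ring A is C1–C5 and C10 (C4 gem-dimethyl, C5 methine, C10 quaternary); C6–C8 is the oxobutyl chain, C9 the ring-bound ketone, C11–C15 the ester chain (C13 methine).

Design remark: C9 is carried as a tert-butyl ester, because an ester on the fully substituted C10 resists acyl–oxygen cleavage whereas tert-butyl leaves by acid-mediated alkyl–oxygen cleavage, and its bulk should help keep the ester away from the allyl unit in step 8.

Assumption: the (S) ligand in step 16 is taken to give the drawn configuration; should a first run show the opposite sense, the antipodal ligand is used and nothing else changes. In step 8, a first run settles the choice of ligand enantiomer.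

Step 1
Reactants: 1 2,2-dimethylpent-4-enal; 2 triethyl phosphonoacetate
Product: 4 ethyl (E)-4,4-dimethylhepta-2,6-dienoate, via sodium phosphonate carbanion 3 (not isolated)
Conditions: NaH, THF, 0 °C; then 1, 0 °C → rt
Reagents that add atoms: none
Why: Horner–Wadsworth–Emmons olefination of a non-enolisable α-quaternary aldehyde with the stabilised phosphonate anion should give the (E)-enoate.

Step 2
Reactants: 4 ethyl (E)-4,4-dimethylhepta-2,6-dienoate
Product: 5 (E)-4,4-dimethylhepta-2,6-dien-1-ol
Conditions: iBu2AlH (2.5 equiv), CH2Cl2, −78 °C; aq. Rochelle salt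
Reagents that add atoms: none
Why: Low-temperature aluminium hydride reduction of a conjugated ester proceeds by two 1,2-additions to the allylic alcohol and leaves both alkenes alone.

Step 3
Reactants: 5 (E)-4,4-dimethylhepta-2,6-dien-1-ol
Product: 6 (E)-4,4-dimethylhepta-2,6-dien-1-yl methyl carbonate
Conditions: ClCO2Me, pyridine, CH2Cl2, 0 °C
Reagents that add atoms: methyl chloroformate, COC(=O)Cl
Why: Acylation of the primary allylic alcohol with a chloroformate installs the leaving group that later ionises and supplies its own base.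

Step 4
Reactants: 6 (E)-4,4-dimethylhepta-2,6-dien-1-yl methyl carbonate
Product: 8 (E)-7-hydroxy-4,4-dimethylhept-2-en-1-yl methyl carbonate, via B-alkyl-9-borabicyclononane 7 (not isolated)
Conditions: 9-borabicyclo[3.3.1]nonane (9-BBN, 0.5 M in THF), 0 °C → rt; then 30% H2O2, aq. NaOAc, 0 °C → rt
Reagents that add atoms: hydrogen peroxide, OO
Why: Anti-Markovnikov hydroboration–oxidation, in which 9-BBN selects the monosubstituted terminal alkene over the 1,2-disubstituted alkene beside the quaternary carbon and buffered peroxide spares the carbonate.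

Step 5
Reactants: 8 (E)-7-hydroxy-4,4-dimethylhept-2-en-1-yl methyl carbonate
Product: 9 (E)-4,4-dimethyl-7-oxohept-2-en-1-yl methyl carbonate
Conditions: 2,2,6,6-tetramethylpiperidin-1-oxyl (10 mol%), PhI(OAc)2, CH2Cl2, rt
Reagents that add atoms: none
Why: Oxoammonium-mediated oxidation of a primary alcohol stops at the aldehyde and does not touch the allylic carbonate.

Step 6
Reactants: 9 (E)-4,4-dimethyl-7-oxohept-2-en-1-yl methyl carbonate; 10 tert-butyl propanoate
Product: 12 tert-butyl (E)-3-hydroxy-9-[(methoxycarbonyl)oxy]-2,6,6-trimethylnon-7-enoate (mixture of diastereomers), via lithium ester enolate 11 (not isolated)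
Conditions: LiN(iPr)2, THF, −78 °C; then 9, −78 °C; AcOH quench
Reagents that add atoms: none
Why: Directed aldol addition of the preformed lithium ester enolate to the aldehyde is far faster at −78 °C than attack on the carbonate, and the two new centres are erased in steps 7 and 8.

Step 7
Reactants: 12 tert-butyl (E)-3-hydroxy-9-[(methoxycarbonyl)oxy]-2,6,6-trimethylnon-7-enoate
Product: 13 tert-butyl (E)-9-[(methoxycarbonyl)oxy]-2,6,6-trimethyl-3-oxonon-7-enoate
Conditions: Dess–Martin periodinane, CH2Cl2, rt
Reagents that add atoms: none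
Why: Dess–Martin oxidation of the secondary alcohol gives the β-keto ester without base, so the carbonate survives.

Step 8
Reactants: 13 tert-butyl (E)-9-[(methoxycarbonyl)oxy]-2,6,6-trimethyl-3-oxonon-7-enoate
Product: 15 tert-butyl (1S,2R)-1,3,3-trimethyl-6-oxo-2-vinylcyclohexane-1-carboxylate, via allylpalladium enolate 14 (not isolated)
Conditions: Pd2(dba)3·CHCl3 (2.5 mol%), trans-N,N'-bis[2-(diphenylphosphino)benzoyl]cyclohexane-1,2-diamine (7.5 mol%, the enantiomer chosen for the required configuration of 15), CH2Cl2 (0.02 M), 0 °C → rt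
Reagents that add atoms: none
Why: Zerovalent palladium ionises the allylic carbonate with loss of CO2 and methoxide, the methoxide deprotonates the β-keto ester, and the enolate carbon C10 then attacks the allyl terminus C5 on the face opposite to palladium. The closest known reaction type is the palladium-catalysed asymmetric intramolecular allylic alkylation of β-keto esters that carry an allylic carbonate or acetate, which delivers 2-vinylcycloalkanone carboxylates. Ring A closes in a 6-exo mode at the proximal allyl terminus, since attack at C7 would need an eight-membered ring, O-allylation is reversible under the catalyst, and the quaternary C4 leaves no β-hydrogen for diene formation. C5 is set by the chiral diphosphine, because the two diastereomeric allyl complexes interconvert through the unsubstituted terminus C7 and the ligand pocket decides which one is attacked. C10 is set relative to C5 in the chair-like closure, in which the bulky, conjugated tert-butyl ester is expected to turn away from the allyl–palladium unit so that the methyl group ends cis to vinyl. The step therefore needs regio-, enantio- and diastereocontrol, and tether length, the C4 gem-dimethyl group and the size of the ester are the substrate features meant to secure them, the last being the least certain.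

Step 9
Reactants: 15 tert-butyl (1S,2R)-1,3,3-trimethyl-6-oxo-2-vinylcyclohexane-1-carboxylate
Product: 16 tert-butyl (1S,2R)-6-hydroxy-1,3,3-trimethyl-2-vinylcyclohexane-1-carboxylate (C6 epimers)
Conditions: NaBH4, MeOH, 0 °C
Reagents that add atoms: none
Why: Borohydride reduction takes the ring ketone but not the tert-butyl ester or the alkene, and the carbinol configuration is immaterial because this oxygen is removed.

Step 10
Reactants: 16 tert-butyl (1S,2R)-6-hydroxy-1,3,3-trimethyl-2-vinylcyclohexane-1-carboxylate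
Product: 17 tert-butyl (1S,2R)-6-[(1H-imidazole-1-carbothioyl)oxy]-1,3,3-trimethyl-2-vinylcyclohexane-1-carboxylate (C6 epimers)
Conditions: 1,1'-thiocarbonyldiimidazole, 4-(dimethylamino)pyridine (cat.), ClCH2CH2Cl, 80 °C
Reagents that add atoms: 1,1'-thiocarbonyldiimidazole, S=C(n1ccnc1)n1ccnc1
Why: Neutral thioacylation of the hindered secondary alcohol avoids an alkoxide that could open the ring by retro-aldol cleavage beside the quaternary carbon.

Step 11
Reactants: 17 tert-butyl (1S,2R)-6-[(1H-imidazole-1-carbothioyl)oxy]-1,3,3-trimethyl-2-vinylcyclohexane-1-carboxylate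
Product: 18 tert-butyl (1R,2R)-1,3,3-trimethyl-2-vinylcyclohexane-1-carboxylate
Conditions: Bu3SnH, 2,2'-azobis(2-methylpropionitrile) (cat.), toluene, 110 °C
Reagents that add atoms: none
Why: Barton–McCombie deoxygenation, in which the stannyl radical adds to C=S, the C1–O bond fragments, and the secondary C1 radical takes hydrogen from Bu3SnH faster than it could close in a 4-exo or 5-endo mode onto vinyl.

Step 12
Reactants: 18 tert-butyl (1R,2R)-1,3,3-trimethyl-2-vinylcyclohexane-1-carboxylate
Product: 20 tert-butyl (1R,2R)-2-(but-3-en-1-yl)-1,3,3-trimethylcyclohexane-1-carboxylate, via B-alkyl-9-borabicyclononane 19 (not isolated)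
Conditions: 9-BBN dimer, THF, 65 °C; then vinyl bromide (1 M in THF), PdCl2(dppf) (5 mol%), 3 M aq. NaOH, 50 °C, sealed tube
Reagents that add atoms: vinyl bromide, C=CBr
Why: Hydroboration puts boron on the terminal carbon C7 and B-alkyl Suzuki–Miyaura coupling with vinyl bromide forges C7–C8, giving the butenyl chain as a masked methyl ketone.

Step 13
Reactants: 20 tert-butyl (1R,2R)-2-(but-3-en-1-yl)-1,3,3-trimethylcyclohexane-1-carboxylate
Product: 21 (1R,2R)-2-(but-3-en-1-yl)-1,3,3-trimethylcyclohexane-1-carboxylic acid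
Conditions: CF3CO2H/CH2Cl2 (1:4), 0 °C → rt
Reagents that add atoms: none
Why: Acidolysis of a tert-butyl ester runs by alkyl–oxygen cleavage with loss of isobutene however hindered the carbonyl is, and a monosubstituted alkene tolerates brief exposure to CF3CO2H.

Step 14
Reactants: 21 (1R,2R)-2-(but-3-en-1-yl)-1,3,3-trimethylcyclohexane-1-carboxylic acid
Product: 24 1-[(1R,2R)-2-(but-3-en-1-yl)-1,3,3-trimethylcyclohexyl]ethan-1-one, via lithium carboxylate 22 (not isolated), via dilithium gem-diolate 23 (not isolated)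
Conditions: MeLi (4 equiv), Et2O, 0 °C → reflux; inverse quench into cold 1 M HCl
Reagents that add atoms: methyllithium, [Li]C
Why: Organolithium addition to a lithium carboxylate gives a gem-diolate that cannot add a second time and collapses to the methyl ketone on acidic quench.

Step 15
Reactants: 24 1-[(1R,2R)-2-(but-3-en-1-yl)-1,3,3-trimethylcyclohexyl]ethan-1-one; 25 methyl (E)-4-bromo-3-methylbut-2-enoate
Product: 27 methyl (E)-6-[(1R,2R)-2-(but-3-en-1-yl)-1,3,3-trimethylcyclohexyl]-3-methyl-6-oxohex-2-enoate, via lithium ketone enolate 26 (not isolated)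
Conditions: LiN(iPr)2, THF, −78 °C; then 25, DMPU, −78 → −20 °C
Reagents that add atoms: none
Why: Deprotonation can occur only at the C11 methyl group because C10 is quaternary, and SN2 alkylation of the lithium enolate by the primary allylic bromide forms C11–C12 with the (E)-alkene retained.

Step 16
Reactants: 27 methyl (E)-6-[(1R,2R)-2-(but-3-en-1-yl)-1,3,3-trimethylcyclohexyl]-3-methyl-6-oxohex-2-enoate
Product: 28 methyl (3R)-6-[(1R,2R)-2-(but-3-en-1-yl)-1,3,3-trimethylcyclohexyl]-3-methyl-6-oxohexanoate
Conditions: Cu(OAc)2·H2O (5 mol%), (S)-2,2'-bis(di-p-tolylphosphino)-1,1'-binaphthyl (5.5 mol%), (EtO)2MeSiH, t-BuOH, toluene, 0 °C → rt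
Reagents that add atoms: none
Why: Copper hydride asymmetric conjugate reduction, in which the bisphosphine-bound hydride adds to one face of C13 of the (E)-enoate to set 13R and tert-butanol protonates the copper enolate before it can add to the hindered C9 ketone, while the isolated alkene is inert.

Step 17
Reactants: 28 methyl (3R)-6-[(1R,2R)-2-(but-3-en-1-yl)-1,3,3-trimethylcyclohexyl]-3-methyl-6-oxohexanoate
Product: 29 (3R)-6-[(1R,2R)-2-(but-3-en-1-yl)-1,3,3-trimethylcyclohexyl]-3-methyl-6-oxohexanoic acid
Conditions: LiOH·H2O, THF/MeOH/H2O, rt; then 1 M HCl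
Reagents that add atoms: lithium hydroxide, [Li+].[OH-]
Why: Saponification of the unhindered methyl ester cannot epimerise C13, which is β to the carboxyl, and is run while the C8 ketone is still masked so that no base-mediated aldol between C8 and C9 carbonyls is possible.

Step 18
Reactants: 29 (3R)-6-[(1R,2R)-2-(but-3-en-1-yl)-1,3,3-trimethylcyclohexyl]-3-methyl-6-oxohexanoic acid
Product: 30 (3R)-3-methyl-6-oxo-6-[(1R,2R)-1,3,3-trimethyl-2-(3-oxobutyl)cyclohexyl]hexanoic acid
Conditions: PdCl2 (10 mol%), CuCl, O2 (1 atm), DMF/H2O (7:1), rt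
Reagents that add atoms: water, O
Why: Tsuji–Wacker oxidation by divalent palladium converts the terminal alkene into the C8 methyl ketone with Markovnikov selectivity and tolerates the free acid and the hindered ketone.

Step 19
Reactants: 30 (3R)-3-methyl-6-oxo-6-[(1R,2R)-1,3,3-trimethyl-2-(3-oxobutyl)cyclohexyl]hexanoic acid; 31 (S)-glycidol
Product: 32 [(2R)-oxiran-2-yl]methyl (3R)-3-methyl-6-oxo-6-[(1R,2R)-1,3,3-trimethyl-2-(3-oxobutyl)cyclohexyl]hexanoate
Conditions: N,N'-dicyclohexylcarbodiimide, 4-(dimethylamino)pyridine (cat.), CH2Cl2, 0 °C → rt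
Reagents that add atoms: none
Why: Steglich esterification acylates the primary hydroxyl of glycidol without opening the epoxide, so the glycerol stereocentre is carried in untouched (the descriptor changes only through the priority order).

Step 20
Reactants: 32 [(2R)-oxiran-2-yl]methyl (3R)-3-methyl-6-oxo-6-[(1R,2R)-1,3,3-trimethyl-2-(3-oxobutyl)cyclohexyl]hexanoate
Product: 33 (2R)-3-(acetyloxy)-2-hydroxypropyl (3R)-3-methyl-6-oxo-6-[(1R,2R)-1,3,3-trimethyl-2-(3-oxobutyl)cyclohexyl]hexanoate
Conditions: AcOH (10 equiv), Bu4NOAc (10 mol%), toluene, 60 °C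
Reagents that add atoms: acetic acid, CC(=O)O
Why: Carboxylate opening of a terminal epoxide, in which acetate attacks the unsubstituted epoxide carbon in an SN2 step, leaves the C–O bond at the stereocentre intact and gives the 1,3-diacylglycerol with the free 2-hydroxyl.

Compound list
1 | 2,2-dimethylpent-4-enal | C=CCC(C)(C)C=O | starting material
2 | triethyl phosphonoacetate | CCOC(=O)CP(=O)(OCC)OCC | starting material
3 | sodium salt of triethyl phosphonoacetate (phosphonate carbanion) | CCOC(=O)[CH-]P(=O)(OCC)OCC.[Na+] | intermediate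
4 | ethyl (E)-4,4-dimethylhepta-2,6-dienoate | CCOC(=O)/C=C/C(C)(C)CC=C | intermediate
5 | (E)-4,4-dimethylhepta-2,6-dien-1-ol | OC/C=C/C(C)(C)CC=C | intermediate
6 | (E)-4,4-dimethylhepta-2,6-dien-1-yl methyl carbonate | COC(=O)OC/C=C/C(C)(C)CC=C | intermediate
7 | (E)-7-(9-borabicyclo[3.3.1]nonan-9-yl)-4,4-dimethylhept-2-en-1-yl methyl carbonate | COC(=O)OC/C=C/C(C)(C)CCCB1C2CCCC1CCC2 | intermediate
8 | (E)-7-hydroxy-4,4-dimethylhept-2-en-1-yl methyl carbonate | COC(=O)OC/C=C/C(C)(C)CCCO | intermediate
9 | (E)-4,4-dimethyl-7-oxohept-2-en-1-yl methyl carbonate | COC(=O)OC/C=C/C(C)(C)CCC=O | intermediate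
10 | tert-butyl propanoate | CCC(=O)OC(C)(C)C | starting material
11 | lithium 1-tert-butoxyprop-1-en-1-olate | CC=C([O-])OC(C)(C)C.[Li+] | intermediate
12 | tert-butyl (E)-3-hydroxy-9-[(methoxycarbonyl)oxy]-2,6,6-trimethylnon-7-enoate (diastereomer mixture at C2 and C3) | COC(=O)OC/C=C/C(C)(C)CCC(O)C(C)C(=O)OC(C)(C)C | intermediate
13 | tert-butyl (E)-9-[(methoxycarbonyl)oxy]-2,6,6-trimethyl-3-oxonon-7-enoate (C2 configurationally labile) | COC(=O)OC/C=C/C(C)(C)CCC(=O)C(C)C(=O)OC(C)(C)C | intermediate
14 | allylpalladium enolate zwitterion from 13 (drawn as the η1-allyl form, diphosphine omitted) | [Pd+]C/C=C/C(C)(C)CCC([O-])=C(C)C(=O)OC(C)(C)C | intermediate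
15 | tert-butyl (1S,2R)-1,3,3-trimethyl-6-oxo-2-vinylcyclohexane-1-carboxylate | C=C[C@@H]1C(C)(C)CCC(=O)[C@@]1(C)C(=O)OC(C)(C)C | intermediate
16 | tert-butyl (1S,2R)-6-hydroxy-1,3,3-trimethyl-2-vinylcyclohexane-1-carboxylate (C6 epimers) | C=C[C@@H]1C(C)(C)CCC(O)[C@@]1(C)C(=O)OC(C)(C)C | intermediate
17 | tert-butyl (1S,2R)-6-[(1H-imidazole-1-carbothioyl)oxy]-1,3,3-trimethyl-2-vinylcyclohexane-1-carboxylate (C6 epimers) | C=C[C@@H]1C(C)(C)CCC(OC(=S)n2ccnc2)[C@@]1(C)C(=O)OC(C)(C)C | intermediate
18 | tert-butyl (1R,2R)-1,3,3-trimethyl-2-vinylcyclohexane-1-carboxylate | C=C[C@@H]1C(C)(C)CCC[C@@]1(C)C(=O)OC(C)(C)C | intermediate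
19 | tert-butyl (1R,2R)-2-[2-(9-borabicyclo[3.3.1]nonan-9-yl)ethyl]-1,3,3-trimethylcyclohexane-1-carboxylate | C1CCC2CCCC1B2CC[C@@H]3C(C)(C)CCC[C@@]3(C)C(=O)OC(C)(C)C | intermediate
20 | tert-butyl (1R,2R)-2-(but-3-en-1-yl)-1,3,3-trimethylcyclohexane-1-carboxylate | C=CCC[C@@H]1C(C)(C)CCC[C@@]1(C)C(=O)OC(C)(C)C | intermediate
21 | (1R,2R)-2-(but-3-en-1-yl)-1,3,3-trimethylcyclohexane-1-carboxylic acid | C=CCC[C@@H]1C(C)(C)CCC[C@@]1(C)C(=O)O | intermediate
22 | lithium (1R,2R)-2-(but-3-en-1-yl)-1,3,3-trimethylcyclohexane-1-carboxylate | C=CCC[C@@H]1C(C)(C)CCC[C@@]1(C)C(=O)[O-].[Li+] | intermediate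
23 | dilithium 1-[(1R,2R)-2-(but-3-en-1-yl)-1,3,3-trimethylcyclohexyl]ethane-1,1-bis(olate) | C=CCC[C@@H]1C(C)(C)CCC[C@@]1(C)C(C)([O-])[O-].[Li+].[Li+] | intermediate
24 | 1-[(1R,2R)-2-(but-3-en-1-yl)-1,3,3-trimethylcyclohexyl]ethan-1-one | C=CCC[C@@H]1C(C)(C)CCC[C@@]1(C)C(C)=O | intermediate
25 | methyl (E)-4-bromo-3-methylbut-2-enoate | COC(=O)/C=C(\C)CBr | starting material
26 | lithium 1-[(1R,2R)-2-(but-3-en-1-yl)-1,3,3-trimethylcyclohexyl]ethen-1-olate | C=CCC[C@@H]1C(C)(C)CCC[C@@]1(C)C(=C)[O-].[Li+] | intermediate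
27 | methyl (E)-6-[(1R,2R)-2-(but-3-en-1-yl)-1,3,3-trimethylcyclohexyl]-3-methyl-6-oxohex-2-enoate | C=CCC[C@@H]1C(C)(C)CCC[C@@]1(C)C(=O)CC/C(C)=C/C(=O)OC | intermediate
28 | methyl (3R)-6-[(1R,2R)-2-(but-3-en-1-yl)-1,3,3-trimethylcyclohexyl]-3-methyl-6-oxohexanoate | C=CCC[C@@H]1C(C)(C)CCC[C@@]1(C)C(=O)CC[C@@H](C)CC(=O)OC | intermediate
29 | (3R)-6-[(1R,2R)-2-(but-3-en-1-yl)-1,3,3-trimethylcyclohexyl]-3-methyl-6-oxohexanoic acid | C=CCC[C@@H]1C(C)(C)CCC[C@@]1(C)C(=O)CC[C@@H](C)CC(=O)O | intermediate
30 | (3R)-3-methyl-6-oxo-6-[(1R,2R)-1,3,3-trimethyl-2-(3-oxobutyl)cyclohexyl]hexanoic acid | CC(=O)CC[C@@H]1C(C)(C)CCC[C@@]1(C)C(=O)CC[C@@H](C)CC(=O)O | intermediate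
31 | (S)-glycidol, (2S)-oxiran-2-ylmethanol | OC[C@H]1CO1 | starting material
32 | [(2R)-oxiran-2-yl]methyl (3R)-3-methyl-6-oxo-6-[(1R,2R)-1,3,3-trimethyl-2-(3-oxobutyl)cyclohexyl]hexanoate | CC(=O)CC[C@@H]1C(C)(C)CCC[C@@]1(C)C(=O)CC[C@@H](C)CC(=O)OC[C@H]2CO2 | intermediate
33 | (2R)-3-(acetyloxy)-2-hydroxypropyl (3R)-3-methyl-6-oxo-6-[(1R,2R)-1,3,3-trimethyl-2-(3-oxobutyl)cyclohexyl]hexanoate (CNP0140002.1) | CC(=O)CC[C@@H]1C(C)(C)CCC[C@@]1(C)C(=O)CC[C@@H](C)CC(=O)OC[C@H](O)COC(C)=O | target

Total step count: 20. Longest linear sequence: 20 steps, from 1 to 33; compounds 2, 10, 25 and 31 are purchased.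

Steps most likely to fail

Step 8. Face selection at C5 by the ligand may be weak, the ester instead of the methyl group may end cis to vinyl, or closure at the allyl terminus beside C4 may be too slow in the crowded chiral pocket. The fallback replaces catalyst control by resolution and sets out from 13. Closure with a small achiral catalyst, Pd(PPh3)4 in THF at 65 °C, should give racemic tert-butyl (1S*,2R*)-1,3,3-trimethyl-6-oxo-2-vinylcyclohexane-1-carboxylate F1, with any C10 epimer removed on silica. Preparative chromatography on a cellulose tris(3,5-dimethylphenylcarbamate) phase would then separate the enantiomers, and the (1S,2R) enantiomer comes back to the route as 15.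

Step 16. Hydride delivery may discriminate poorly between the faces of the methyl/alkyl-substituted (E)-enoate, and the copper enolate may add to the C9 carbonyl or the ketone may be hydrosilylated. The fallback replaces hydride conjugate addition by carboxylate-directed hydrogenation and sets out from 27. Saponification with LiOH should give (E)-6-[(1R,2R)-2-(but-3-en-1-yl)-1,3,3-trimethylcyclohexyl]-3-methyl-6-oxohex-2-enoic acid F2. Tsuji–Wacker oxidation (PdCl2, CuCl, O2, DMF/H2O) should then give (E)-3-methyl-6-oxo-6-[(1R,2R)-1,3,3-trimethyl-2-(3-oxobutyl)cyclohexyl]hex-2-enoic acid F3. Hydrogenation of F3 with Ru(OAc)2(BINAP) under H2 pressure in MeOH, using the BINAP antipode that turns geranic acid into (R)-citronellic acid, should set 13R without any enolate being formed. The fallback comes back to the route at 30.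

Step 20. Acetate may attack the internal epoxide carbon in part, and acyl groups may migrate across the glycerol unit at 60 °C, which would erode regio- and stereochemical purity at the glycerol centre. The fallback replaces epoxide opening by a protected glycerol and sets out from 30. Carbodiimide esterification with (S)-solketal, OC[C@H]1COC(C)(C)O1, should give [(4R)-2,2-dimethyl-1,3-dioxolan-4-yl]methyl (3R)-3-methyl-6-oxo-6-[(1R,2R)-1,3,3-trimethyl-2-(3-oxobutyl)cyclohexyl]hexanoate F4. Aqueous AcOH (80%) at 40 °C would free (2R)-2,3-dihydroxypropyl (3R)-3-methyl-6-oxo-6-[(1R,2R)-1,3,3-trimethyl-2-(3-oxobutyl)cyclohexyl]hexanoate F5. AcCl with 2,4,6-collidine in CH2Cl2 at −78 °C should then acetylate only the primary hydroxyl, and the fallback comes back to the route at 33.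

Further compounds
F1 | step 8 | racemic tert-butyl (1S*,2R*)-1,3,3-trimethyl-6-oxo-2-vinylcyclohexane-1-carboxylate | C=C[C@@H]1C(C)(C)CCC(=O)[C@@]1(C)C(=O)OC(C)(C)C.C=C[C@H]1C(C)(C)CCC(=O)[C@]1(C)C(=O)OC(C)(C)C
F2 | step 16 | (E)-6-[(1R,2R)-2-(but-3-en-1-yl)-1,3,3-trimethylcyclohexyl]-3-methyl-6-oxohex-2-enoic acid | C=CCC[C@@H]1C(C)(C)CCC[C@@]1(C)C(=O)CC/C(C)=C/C(=O)O
F3 | step 16 | (E)-3-methyl-6-oxo-6-[(1R,2R)-1,3,3-trimethyl-2-(3-oxobutyl)cyclohexyl]hex-2-enoic acid | CC(=O)CC[C@@H]1C(C)(C)CCC[C@@]1(C)C(=O)CC/C(C)=C/C(=O)O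
F4 | step 20 | [(4R)-2,2-dimethyl-1,3-dioxolan-4-yl]methyl (3R)-3-methyl-6-oxo-6-[(1R,2R)-1,3,3-trimethyl-2-(3-oxobutyl)cyclohexyl]hexanoate | CC(=O)CC[C@@H]1C(C)(C)CCC[C@@]1(C)C(=O)CC[C@@H](C)CC(=O)OC[C@H]2COC(C)(C)O2
F5 | step 20 | (2R)-2,3-dihydroxypropyl (3R)-3-methyl-6-oxo-6-[(1R,2R)-1,3,3-trimethyl-2-(3-oxobutyl)cyclohexyl]hexanoate | CC(=O)CC[C@@H]1C(C)(C)CCC[C@@]1(C)C(=O)CC[C@@H](C)CC(=O)OC[C@H](O)CO
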